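**Retrosynthetic overview**

1. Primed locants are those of the six-membered carbocycle: C1' is the carbinol carbon bearing the dienoic acid chain, C2' carries a methyl, C4' is the ketone, and quaternary C6' carries CH3 and the acylated C8'H2O. The C1'–OH and C4'=O stand 1,4 across C2'=C3', the imprint of O2 added across a C1'=C2'–C3'=C4' ring diene whose only ring stereocentre is C6'. Hence 20 ⇐ silyl ether 19 ⇐ tetraene acid 17 by photo-oxygenation and Kornblum–DeLaMare opening.
2. 17 ⇐ Stille coupling (C1'–C5 bond) of dienyl triflate 12 with stannyl dienoic acid 16, made from but-2-ynoic acid 13 through Z iodo acid 14 and bis-stannane 15.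
3. 12 ⇐ keto ester 11 (Tf2O) ⇐ hydroxymethyl ketone 3 + half ester 10; 3 ⇐ catalytic asymmetric hydroxymethylation of silyl dienol ether 2 of enone 1, which sets C6'.
4. 10 ⇐ (R)-mevalonolactone 4. Its carboxyl carbon must become the ester to C8' and its C5 the methyl ester, so the carboxyl is held as a benzyl ester while C5 is oxidised and methylated; plain methanolysis and oxidation would give the mirror-image half ester.
5. Ring order: the carbocycle is carried from 1 and no lasting ring is built; the only ring closed is the 1,2-dioxine of endoperoxide 18, formed and opened within the key step.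

Key step: step 13

Assumption: the (R,R) ligand of step 2 is taken to give (S)-3, by analogy with cyclic 2-methyl ketone enolates that bear an sp2 substituent on the carbonyl carbon; should the sense be opposite, the (S,S) ligand is used and nothing else changes.

**Route**

Step 1
Reactants: 1 2,6-dimethylcyclohex-2-en-1-one
Product: 2 1,3-dimethyl-2-(trimethylsilyloxy)cyclohexa-1,3-diene
Conditions: LiN(iPr)2, Me3SiCl (in situ quench), THF, −78 °C
Reagents that add atoms: chlorotrimethylsilane, C[Si](C)(C)Cl
Why: Kinetic deprotonation of the enone at C6 (alpha-prime rather than gamma) and O-silylation of the cross-conjugated enolate (silyl enol ether formation) should give the dienol ether, in which the old C6 stereocentre is erased.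

Step 2
Reactants: 2 1,3-dimethyl-2-(trimethylsilyloxy)cyclohexa-1,3-diene
Product: 3 (S)-6-(hydroxymethyl)-2,6-dimethylcyclohex-2-en-1-one
Conditions: aq. HCHO, Sc(OTf)3 (10 mol %), (R,R)-6,6'-bis(1-hydroxy-2,2-dimethylpropyl)-2,2'-bipyridine (12 mol %), DME/H2O 9:1, −20 °C
Reagents that add atoms: formaldehyde, C=O
Why: Mukaiyama-type aldol addition (catalytic asymmetric hydroxymethylation of a silicon enolate with aqueous formaldehyde) in which the chiral Sc(OTf)3–bipyridine complex binds formaldehyde and screens one face of the fully substituted enol carbon, so the quaternary centre C6 is set by the catalyst.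

Step 3
Reactants: 4 (R)-mevalonolactone
Product: 6 benzyl (R)-3,5-dihydroxy-3-methylpentanoate, via potassium (R)-mevalonate 5 (not isolated)
Conditions: KOH, H2O, 40 °C; evaporate; BnBr, DMF, rt
Reagents that add atoms: potassium hydroxide, [K+].[OH-]; benzyl bromide, BrCc1ccccc1
Why: Saponification of the lactone and SN2 O-benzylation of the carboxylate mark the original carboxyl carbon, which must later be joined to C8', as a benzyl ester, while the tertiary carbinol centre is not touched.

Step 4
Reactants: 6 benzyl (R)-3,5-dihydroxy-3-methylpentanoate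
Product: 7 (R)-5-(benzyloxy)-3-hydroxy-3-methyl-5-oxopentanoic acid
Conditions: 2,2,6,6-tetramethylpiperidin-1-oxyl (cat.), PhI(OAc)2, MeCN/H2O, rt
Reagents that add atoms: water, O
Why: Oxoammonium-mediated oxidation takes only the primary alcohol through the aldehyde hydrate to the acid and leaves the tertiary alcohol and the benzyl ester alone; using fresh 6 at once forestalls relactonisation.

Step 5
Reactants: 7 (R)-5-(benzyloxy)-3-hydroxy-3-methyl-5-oxopentanoic acid
Product: 8 1-benzyl 5-methyl (R)-3-hydroxy-3-methylpentanedioate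
Conditions: Me3SiCHN2, PhMe/MeOH, 0 °C
Reagents that add atoms: (trimethylsilyl)diazomethane, C[Si](C)(C)C=[N+]=[N-]
Why: O-methylation of the acid by the diazoalkane under neutral conditions should give the mixed diester without transesterification, so the two arms stay distinct and the centre keeps its configuration.

Step 6
Reactants: 8 1-benzyl 5-methyl (R)-3-hydroxy-3-methylpentanedioate
Product: 9 1-benzyl 5-methyl (R)-3-methyl-3-(triethylsilyloxy)pentanedioate
Conditions: Et3SiOTf, 2,6-lutidine, CH2Cl2, −78 → 0 °C
Reagents that add atoms: triethylsilyl triflate, CC[Si](CC)(CC)OS(=O)(=O)C(F)(F)F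
Why: Silylation of the hindered tertiary alcohol with a silyl triflate and a non-nucleophilic base masks this oxygen against the acylating and triflating reagents of later steps.

Step 7
Reactants: 9 1-benzyl 5-methyl (R)-3-methyl-3-(triethylsilyloxy)pentanedioate
Product: 10 (S)-5-methoxy-3-methyl-5-oxo-3-(triethylsilyloxy)pentanoic acid
Conditions: H2 (1 atm), Pd/C, EtOAc, rt
Reagents that add atoms: none
Why: Hydrogenolysis of the benzyl ester frees the carboxyl that stems from the lactone carbonyl while the methyl ester and silyl ether survive; the change of descriptor from R to S reflects only the CIP priorities.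

Step 8
Reactants: 3 (S)-6-(hydroxymethyl)-2,6-dimethylcyclohex-2-en-1-one; 10 (S)-5-methoxy-3-methyl-5-oxo-3-(triethylsilyloxy)pentanoic acid
Product: 11 [(1S)-1,3-dimethyl-2-oxocyclohex-3-en-1-yl]methyl methyl (3R)-3-methyl-3-(triethylsilyloxy)pentanedioate
Conditions: DCC, 4-(dimethylamino)pyridine (cat.), CH2Cl2, 0 °C → rt
Reagents that add atoms: none
Why: Steglich esterification (carbodiimide activation and acyl transfer through the acylpyridinium) should acylate the neopentyl-type primary alcohol under conditions too mild for retro-aldol loss of formaldehyde from 3 or for scrambling of the two ester arms of 10.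

Step 9
Reactants: 11 [(1S)-1,3-dimethyl-2-oxocyclohex-3-en-1-yl]methyl methyl (3R)-3-methyl-3-(triethylsilyloxy)pentanedioate
Product: 12 [(1S)-1,3-dimethyl-2-(trifluoromethylsulfonyloxy)cyclohexa-2,4-dien-1-yl]methyl methyl (3R)-3-methyl-3-(triethylsilyloxy)pentanedioate
Conditions: Tf2O, 2,6-di-tert-butyl-4-methylpyridine, CH2Cl2, 0 °C → rt
Reagents that add atoms: triflic anhydride, O=S(=O)(OS(=O)(=O)C(F)(F)F)C(F)(F)F
Why: Enol triflate formation with Tf2O and a hindered pyridine, in which O-triflation of the enone carbonyl is followed by loss of a C4 proton (the only one available, since C6 is quaternary), should give the conjugated 1,3-dienyl triflate without a strong base that could cause E1cB loss of the silyloxy group from the glutarate.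

Step 10
Reactants: 13 but-2-ynoic acid
Product: 14 (Z)-3-iodobut-2-enoic acid
Conditions: NaI, AcOH, 110 °C
Reagents that add atoms: sodium iodide, [Na+].[I-]
Why: Conjugate hydroiodination of the ynoic acid (iodide to C3, anti protonation at C2) should place iodine cis to the carboxyl, which fixes the later 2Z geometry.

Step 11
Reactants: 14 (Z)-3-iodobut-2-enoic acid; 15 (E)-1,2-bis(tributylstannyl)ethene
Product: 16 (2Z,4E)-3-methyl-5-(tributylstannyl)penta-2,4-dienoic acid
Conditions: PdCl2(MeCN)2 (cat.), DMF, rt, 15 in excess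
Reagents that add atoms: none
Why: Stille coupling in which the Z vinyl iodide adds to zerovalent palladium with retention and one tin of the excess bis-stannane is transferred, so the 2Z,4E stannyl dienoic acid should result and double coupling is suppressed.

Step 12
Reactants: 12 [(1S)-1,3-dimethyl-2-(trifluoromethylsulfonyloxy)cyclohexa-2,4-dien-1-yl]methyl methyl (3R)-3-methyl-3-(triethylsilyloxy)pentanedioate; 16 (2Z,4E)-3-methyl-5-(tributylstannyl)penta-2,4-dienoic acid
Product: 17 ring-diene tetraenoic acid carrying the silylated glutarate ester on C8'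
Conditions: Pd2(dba)3 (cat.), AsPh3, NMP, 40 °C
Reagents that add atoms: none
Why: Stille coupling of the dienyl triflate with the alkenyl stannane under conditions suited to hindered cyclohexenyl triflates should form the C1'–C5 bond with retention of both alkene geometries, tolerating the free acid, the esters and the silyl ether and leaving C6' untouched.

Step 13
Reactants: 17 ring-diene tetraenoic acid carrying the silylated glutarate ester on C8'
Product: 19 triethylsilyl ether of the target at the glutarate hydroxyl, via ring endoperoxide 18 (not isolated)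
Conditions: O2, 5,10,15,20-tetraphenylporphyrin (cat.), hν (>500 nm), CH2Cl2, −78 °C; then Et3N (3 equiv), −78 °C → rt
Reagents that add atoms: dioxygen, O=O
Why: Energy transfer from the triplet sensitiser gives singlet oxygen, which adds suprafacially across C1' and C4' of the s-cis ring diene in a concerted [4+2] cycloaddition, and triethylamine then removes the only bridgehead hydrogen (C4'–H) so that the O–O bond breaks to the C4' ketone and the C1' alkoxide (Kornblum–DeLaMare rearrangement). The closest known reaction type is the dye-sensitised photo-oxygenation of 1-alkenylcyclohexa-1,3-dienes and the base-induced rearrangement of the resulting 2,3-dioxabicyclo[2.2.2]octenes to 4-hydroxycyclohex-2-enones. The one ring closed is the six-membered 1,2-dioxine ring of 18, formed by [4+2] cycloaddition with both C–O bonds made in one suprafacial event and opened again in the same pot, so no new ring remains in 19. The new stereocentre C1' is fixed by the face of dioxygen attack, which quaternary C6' controls: approach anti to the acyloxymethyl arm and syn to the small methyl should be favoured by the bulk of the arm and by repulsion between its ester oxygens and the incoming dioxygen, and the low temperature is chosen to sharpen this preference. Site selectivity among the three diene units is needed and is secured because only the ring diene is locked s-cis and electron-rich while the dienoic acid is electron-poor, a red-light sensitiser of low triplet energy is chosen so that the 2Z alkene is not isomerised, and the base step has no regiochemical choice because C1' carries no hydrogen.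

Step 14
Reactants: 19 triethylsilyl ether of the target at the glutarate hydroxyl
Product: 20 target CNP0274837.1
Conditions: HF·pyridine, pyridine, THF, 0 °C
Reagents that add atoms: none
Why: Fluoride-mediated desilylation with pyridine-buffered HF should cleave the tertiary triethylsilyl ether without touching the esters, the enone, the dienoic acid or the doubly allylic C1' carbinol.

**Compound list**

1 | 2,6-dimethylcyclohex-2-en-1-one (racemic) | CC1CCC=C(C)C1=O | starting material
2 | 1,3-dimethyl-2-(trimethylsilyloxy)cyclohexa-1,3-diene | CC1=C(O[Si](C)(C)C)C(C)=CCC1 | intermediate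
3 | (S)-6-(hydroxymethyl)-2,6-dimethylcyclohex-2-en-1-one | OC[C@]1(C)CCC=C(C)C1=O | intermediate
4 | (R)-mevalonolactone, (R)-4-hydroxy-4-methyltetrahydropyran-2-one | C[C@@]1(O)CCOC(=O)C1 | starting material
5 | potassium (R)-3,5-dihydroxy-3-methylpentanoate (potassium (R)-mevalonate) | C[C@@](O)(CCO)CC(=O)[O-].[K+] | intermediate (not isolated)
6 | benzyl (R)-3,5-dihydroxy-3-methylpentanoate | C[C@@](O)(CCO)CC(=O)OCc1ccccc1 | intermediate
7 | (R)-5-(benzyloxy)-3-hydroxy-3-methyl-5-oxopentanoic acid | C[C@@](O)(CC(=O)O)CC(=O)OCc1ccccc1 | intermediate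
8 | 1-benzyl 5-methyl (R)-3-hydroxy-3-methylpentanedioate | COC(=O)C[C@@](C)(O)CC(=O)OCc1ccccc1 | intermediate
9 | 1-benzyl 5-methyl (R)-3-methyl-3-(triethylsilyloxy)pentanedioate | COC(=O)C[C@@](C)(O[Si](CC)(CC)CC)CC(=O)OCc1ccccc1 | intermediate
10 | (S)-5-methoxy-3-methyl-5-oxo-3-(triethylsilyloxy)pentanoic acid | COC(=O)C[C@@](C)(O[Si](CC)(CC)CC)CC(=O)O | intermediate
11 | [(1S)-1,3-dimethyl-2-oxocyclohex-3-en-1-yl]methyl methyl (3R)-3-methyl-3-(triethylsilyloxy)pentanedioate | COC(=O)C[C@@](C)(O[Si](CC)(CC)CC)CC(=O)OC[C@]1(C)CCC=C(C)C1=O | intermediate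
12 | [(1S)-1,3-dimethyl-2-(trifluoromethylsulfonyloxy)cyclohexa-2,4-dien-1-yl]methyl methyl (3R)-3-methyl-3-(triethylsilyloxy)pentanedioate | COC(=O)C[C@@](C)(O[Si](CC)(CC)CC)CC(=O)OC[C@]1(C)CC=CC(C)=C1OS(=O)(=O)C(F)(F)F | intermediate
13 | but-2-ynoic acid | CC#CC(=O)O | starting material
14 | (Z)-3-iodobut-2-enoic acid | C/C(I)=C/C(=O)O | intermediate
15 | (E)-1,2-bis(tributylstannyl)ethene | CCCC[Sn](CCCC)(CCCC)/C=C/[Sn](CCCC)(CCCC)CCCC | starting material
16 | (2Z,4E)-3-methyl-5-(tributylstannyl)penta-2,4-dienoic acid | CCCC[Sn](CCCC)(CCCC)/C=C/C(C)=C\C(=O)O | intermediate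
17 | (2Z,4E)-5-[(6R)-6-({[(3R)-5-methoxy-3-methyl-5-oxo-3-(triethylsilyloxy)pentanoyl]oxy}methyl)-2,6-dimethylcyclohexa-1,3-dien-1-yl]-3-methylpenta-2,4-dienoic acid | COC(=O)C[C@@](C)(O[Si](CC)(CC)CC)CC(=O)OC[C@]1(C)CC=CC(C)=C1/C=C/C(C)=C\C(=O)O | intermediate
18 | endoperoxide: 2,3-dioxabicyclo[2.2.2]oct-5-ene with the (1E,3Z)-4-carboxy-3-methylbuta-1,3-dienyl chain on bridgehead C1 (C1'), methyl on C6 (C2'), methyl and the silylated glutarate oxymethyl arm on C7 (C6'), hydrogen on bridgehead C4 (C4'); the O–O bridge lies on the face of the C6' methyl, anti to the acyloxymethyl arm | COC(=O)C[C@@](C)(O[Si](CC)(CC)CC)CC(=O)OC[C@]1(C)C[C@@H]2C=C(C)[C@@]1(/C=C/C(C)=C\C(=O)O)OO2 | intermediate (not isolated)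
19 | (2Z,4E)-5-[(1R,6S)-1-hydroxy-6-({[(3R)-5-methoxy-3-methyl-5-oxo-3-(triethylsilyloxy)pentanoyl]oxy}methyl)-2,6-dimethyl-4-oxocyclohex-2-en-1-yl]-3-methylpenta-2,4-dienoic acid | COC(=O)C[C@@](C)(O[Si](CC)(CC)CC)CC(=O)OC[C@]1(C)CC(=O)C=C(C)[C@]1(O)/C=C/C(C)=C\C(=O)O | intermediate
20 | (2Z,4E)-5-[(1R,6S)-1-hydroxy-6-({[(3R)-3-hydroxy-5-methoxy-3-methyl-5-oxopentanoyl]oxy}methyl)-2,6-dimethyl-4-oxocyclohex-2-en-1-yl]-3-methylpenta-2,4-dienoic acid | COC(=O)C[C@@](C)(O)CC(=O)OC[C@]1(C)CC(=O)C=C(C)[C@]1(O)/C=C/C(C)=C\C(=O)O | target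

**Step count**

Total steps: 14. Longest linear sequence: 10 steps (from 4 through steps 3 to 9, then 12, 13 and 14).

**Steps most likely to fail**

Step 13. The risk is weak facial discrimination: dioxygen may add to both faces of the ring diene because CH3 and the acyloxymethyl arm on C6' differ only modestly, so the C1' epimer would accompany 19. The fallback sets out from 3 and comes back at 19. It sets C1' by chelate-controlled 1,2-addition and brings in the C4' oxygen by allylic C–H oxidation, with no cycloaddition.
- Excess HC≡CMgBr in THF/CH2Cl2 at −78 → 0 °C deprotonates the C8' hydroxyl, which then chelates magnesium to the carbonyl oxygen. The alkynyl group should enter anti to the pseudoaxial methyl, that is syn to C8', giving (1R,6S)-1-ethynyl-6-(hydroxymethyl)-2,6-dimethylcyclohex-2-en-1-ol F1.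
- DCC and 4-(dimethylamino)pyridine with 10 acylate only the primary hydroxyl, giving [(1S,2R)-2-ethynyl-2-hydroxy-1,3-dimethylcyclohex-3-en-1-yl]methyl methyl (3R)-3-methyl-3-(triethylsilyloxy)pentanedioate F2.
- Rh2(caprolactamate)4 with t-BuOOH oxidises the ring allylic CH2 (C4') to the enone [(1S,2R)-2-ethynyl-2-hydroxy-1,3-dimethyl-5-oxocyclohex-3-en-1-yl]methyl methyl (3R)-3-methyl-3-(triethylsilyloxy)pentanedioate F3.
- Bu3SnH with PdCl2(PPh3)2 adds syn across the terminal alkyne, giving [(1S,2R)-2-hydroxy-1,3-dimethyl-5-oxo-2-[(E)-2-(tributylstannyl)ethenyl]cyclohex-3-en-1-yl]methyl methyl (3R)-3-methyl-3-(triethylsilyloxy)pentanedioate F4.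
- Stille coupling of F4 with 14 (PdCl2(MeCN)2, DMF) gives 19.

Step 2. The risk is low enantioface discrimination at the fully substituted enol carbon, together with hydrolysis of the silyl enol ether back to 1 in the aqueous medium. The fallback sets out from 2 and comes back at 3. It sets C6 by enantioselective Tsuji allylation and then trims the allyl group to CH2OH.
- Treatment of 2 with diallyl carbonate, Bu4N[Ph3SiF2], Pd2(dba)3 and (S)-4-tert-butyl-2-[2-(diphenylphosphino)phenyl]-4,5-dihydrooxazole in THF should give (S)-6-allyl-2,6-dimethylcyclohex-2-en-1-one F5.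
- RuHCl(CO)(PPh3)3 in toluene moves the double bond to give (S)-2,6-dimethyl-6-[(E)-prop-1-enyl]cyclohex-2-en-1-one F6.
- O3 at −78 °C followed by Me2S cleaves the electron-rich propenyl alkene in preference to the enone, giving (S)-1,3-dimethyl-2-oxocyclohex-3-ene-1-carbaldehyde F7.
- NaBH(OAc)3 reduces only the aldehyde to give 3.

Step 9. The risk is loss of the triethylsilyl group or activation of an ester carbonyl by Tf2O, or no reaction at the encumbered carbonyl. A strong base cannot be used on 11 because the β-silyloxy ester would eliminate. The fallback sets out from 3 and comes back at 12. It forms the triflate before any ester is present.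
- t-BuMe2SiCl and imidazole give (S)-6-[(tert-butyldimethylsilyloxy)methyl]-2,6-dimethylcyclohex-2-en-1-one F8.
- KN(SiMe3)2 with PhNTf2 in THF at −78 °C, where gamma deprotonation is the only path, gives (S)-6-[(tert-butyldimethylsilyloxy)methyl]-2,6-dimethylcyclohexa-1,3-dien-1-yl trifluoromethanesulfonate F9.
- HF·pyridine frees the alcohol, giving (S)-6-(hydroxymethyl)-2,6-dimethylcyclohexa-1,3-dien-1-yl trifluoromethanesulfonate F10.
- DCC and 4-(dimethylamino)pyridine with 10 give 12.

Further compounds
F1 | step 13 | (1R,6S)-1-ethynyl-6-(hydroxymethyl)-2,6-dimethylcyclohex-2-en-1-ol | OC[C@]1(C)CCC=C(C)[C@]1(O)C#C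
F2 | step 13 | [(1S,2R)-2-ethynyl-2-hydroxy-1,3-dimethylcyclohex-3-en-1-yl]methyl methyl (3R)-3-methyl-3-(triethylsilyloxy)pentanedioate | COC(=O)C[C@@](C)(O[Si](CC)(CC)CC)CC(=O)OC[C@]1(C)CCC=C(C)[C@]1(O)C#C
F3 | step 13 | [(1S,2R)-2-ethynyl-2-hydroxy-1,3-dimethyl-5-oxocyclohex-3-en-1-yl]methyl methyl (3R)-3-methyl-3-(triethylsilyloxy)pentanedioate | COC(=O)C[C@@](C)(O[Si](CC)(CC)CC)CC(=O)OC[C@]1(C)CC(=O)C=C(C)[C@]1(O)C#C
F4 | step 13 | [(1S,2R)-2-hydroxy-1,3-dimethyl-5-oxo-2-[(E)-2-(tributylstannyl)ethenyl]cyclohex-3-en-1-yl]methyl methyl (3R)-3-methyl-3-(triethylsilyloxy)pentanedioate | COC(=O)C[C@@](C)(O[Si](CC)(CC)CC)CC(=O)OC[C@]1(C)CC(=O)C=C(C)[C@]1(O)/C=C/[Sn](CCCC)(CCCC)CCCC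
F5 | step 2 | (S)-6-allyl-2,6-dimethylcyclohex-2-en-1-one | C=CC[C@]1(C)CCC=C(C)C1=O
F6 | step 2 | (S)-2,6-dimethyl-6-[(E)-prop-1-enyl]cyclohex-2-en-1-one | C/C=C/[C@]1(C)CCC=C(C)C1=O
F7 | step 2 | (S)-1,3-dimethyl-2-oxocyclohex-3-ene-1-carbaldehyde | O=C[C@]1(C)CCC=C(C)C1=O
F8 | step 9 | (S)-6-[(tert-butyldimethylsilyloxy)methyl]-2,6-dimethylcyclohex-2-en-1-one | CC(C)(C)[Si](C)(C)OC[C@]1(C)CCC=C(C)C1=O
F9 | step 9 | (S)-6-[(tert-butyldimethylsilyloxy)methyl]-2,6-dimethylcyclohexa-1,3-dien-1-yl trifluoromethanesulfonate | CC(C)(C)[Si](C)(C)OC[C@]1(C)CC=CC(C)=C1OS(=O)(=O)C(F)(F)F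
F10 | step 9 | (S)-6-(hydroxymethyl)-2,6-dimethylcyclohexa-1,3-dien-1-yl trifluoromethanesulfonate | OC[C@]1(C)CC=CC(C)=C1OS(=O)(=O)C(F)(F)F
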